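## Structural features

The target is a bicyclo[3.2.1]oct-2-en-8-one, numbered here C1 (allyl bridgehead), C2=C3 (enol ether, methoxy on C3), C4 (carbinol), C5 (methoxy bridgehead), C6 (aryl CH), C7 (methyl CH) and C8 (bridging ketone); the same labels are kept for these atoms in every earlier compound. A cyclohexene ring (C1-C2-C3-C4-C5-C8) and a cyclopentanone ring (C1-C7-C6-C5-C8) share the unit C1-C8-C5, so the ketone lies between two quaternary bridgeheads, one carbon-substituted and one oxygenated. Five stereocentres stand in a row, C4-C5-C6-C7-C1: the C7 methyl is exo (on the C8 side), the 4-hydroxy-3-methoxyphenyl group on C6 is endo and trans to it, and the C4 hydroxyl points to the face of the C6-C7 bridge, cis to the aryl group. The fragile parts are the β-hydroxy ketone C4-C5-C8 (retro-aldol under base), the enol ether C2=C3 (aqueous acid), the terminal alkene (no hydrogenation once it is present) and the free guaiacol-type phenol (oxidants). The real difficulty is to build both quaternary bridgeheads and the C6/C7 pair as one enantiomer while the oxygens on C3, C4, C5 and C8 end at the right oxidation levels. The key step uses the fact that ring C1-C2-C3-C4-C5-C8 has methoxy groups on C3 and C5 on either side of the oxygenated C4 and the allyl group on C1 opposite to it. It is therefore a dearomatized 4-allyl-2,6-dimethoxyphenol with two mirror-related enone arms (C2=C3 and C8=C5), carrying the C6-C7 arylpropyl unit on C1, and the benzylic oxygen on C6 can be passed on to C8.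

## Logic of the disconnections

14 to 13: only the phenolic O–Si bond is cut. A free guaiacol does not survive hypervalent iodine oxidants, so it is unveiled last. One aryl silyl ether that lasts from step 1 to step 10 costs no extra operation. The cleavage must be non-basic because of the β-hydroxy ketone.

13 to 12 to 11: the C4–H bond is cut (carbinol back to ketone) and the C8 carbonyl is taken back to a carbinol. This exchange of oxidation levels is the price of the key step, which puts oxygen on C8 as a hydroxyl and leaves C4 as the enone carbonyl. Oxidizing first avoids having to tell two secondary alcohols apart. The forward steps need an oxidation of a hindered alcohol without retro-aldol, then a reduction that picks the conjugated C4 carbonyl over C8 and attacks from the C8 face.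

11 to 9 (through 10): C5–C6 and C8–O are cut and the oxygen is returned to C6. A bicycle with five stereocentres becomes a monocyclic prochiral dienone whose only lasting stereocentre is C7. The forward step must run oxa-Michael addition, benzylic ionization and enol capture in that order, and must choose one enone arm and one face of C6.

9 to 7 + 8: the C1–allyl bond is cut, which re-aromatizes the ring to a phenol. This removes the quaternary carbon and leaves a simple 1,2-diarylpropanol. The forward step must allylate an oxidized phenol at the para carbon although that carbon bears a secondary alkyl group.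

7 to 6 to 5: the O–benzyl bond is cut, then the C6–H bond (carbinol back to ketone). In the ketone, C7 is α to the carbonyl and epimerizable, so a reduction with dynamic kinetic resolution can set C7 from racemic material. The forward steps need hydrogenolysis before any alkene exists and a reduction that is faster for one ketone enantiomer while the other racemizes.

5 to 2 + 4: the C7–aryl bond is cut. This is the only C–C bond between the two aromatic halves and it is made by enolate arylation. The forward step must stop at mono-arylation and tolerate the aryl silyl ether.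

2 to 1 and 4 to 3: the O–Si and O–benzyl bonds are cut. The two phenols need orthogonal masks: benzyl goes by hydrogenolysis in step 5, silyl by fluoride in step 10.

Two design decisions concern 9. First, the guaiacyl oxygen stays silylated through step 7. A para-silyloxy group still supports benzylic ionization, as para-alkoxy groups do in 2-aryl tetrahydrofurans, and this removes a deprotection before and a reprotection after the key step. Second, C6 in 9 is S (like to C7), not R. This is the epimer expected from Felkin–Anh-controlled reduction of 5, and its adduct 10 has aryl and methyl trans on the tetrahydrofuran ring; the R epimer would give the more strained 2,3-cis adduct. C6 is ionized in step 7, so its configuration does not reach 14.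

## Other disconnections considered

Alternative 1: The cut goes through C2–C3 and C1–C7 and leads to cyclobutanol A2. In A2, C5, C6, C7 and C8 form the four-membered ring, C8 carries the hydroxyl and a penta-1,4-dien-2-yl group (C1, C2 and the later allyl group), and C5 carries the methoxy group and the C4(OSi)–C3 dimethyl acetal chain. In the forward step a strong Lewis acid would ionize the acetal and the 1,1-disubstituted alkene would add through C2 (Prins closure of the six-membered ring). The tertiary C1 cation would then be quenched by a pinacol shift of C7 from C8 to C1, which enlarges the cyclobutane to the cyclopentanone and gives A1.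
- In its favour: two C–C bonds, both rings and the C1 quaternary centre would arise in one stereospecific operation of a well-established class. C8 appears directly as the ketone, which is better than the chosen plan on the redox count at C8.
- Against it here: A1 has a saturated C2–C3 bond. Introducing the enol ether would in practice mean oxidizing C4, dehydrogenating C2–C3 and reducing C4 again, so the C4 configuration carried through the key step would be lost and the route would end with the same selective reduction as the chosen one.
- Mechanism: migration of C5 could compete with migration of C7, the second alkene is a competing Prins partner, and the C4 silyloxy group slows ionization of the neighbouring acetal.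
- Structure: the burden moves to A2, with four contiguous stereocentres, two fully substituted. That is harder to make as one enantiomer than 9.
- Step economy: the key step is as short as step 7, but roughly a dozen operations before it and five or six after it are to be expected, against six before and three after in the chosen plan.

Alternative 2: The whole three-carbon bridge is removed by cutting C1–C2 and C4–C5. This leads to the cyclopentanone enol silane A4 (C1=C8 silyl enol ether, C5 bearing H and methoxy) and methoxymalonyl dichloride A5. In the forward step C1 would be C-acylated by one acyl chloride and the C5 enol by the other (Effenberger-type cyclization) to give the enolized trione A3.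
- In its favour: it is the most convergent plan. Both quaternary bridgeheads and the six-membered ring would form in one operation, C3 arrives with its methoxy group, and C8 is a ketone from the start. On convergence and on the redox count at C8 it is better than the chosen plan.
- Against it here, structure: A3 carries an oxygen on C2 that 14 lacks. Removing it means telling apart the C2 and C4 oxygens of an enolized β-diketone that differ only in their bridgehead neighbours, then reducing the C–O bond, then the same C4 reduction as in the chosen plan (equal on that point).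
- Mechanism: the cyclization is well documented for six-membered ketones giving bicyclo[3.3.1]nonanes. Closing the more strained bicyclo[3.2.1] frame at a methoxy-bearing C5 is less secure, and O-acylation competes.
- Stereochemistry: aryl and methyl are trans, so one of them must be syn to the incoming bridge. Sterics would favour the bridge syn to the smaller methyl, which is the wrong diastereomer (aryl exo). In the chosen plan this choice is made intramolecularly under the control of C7.
- Step economy: A4 must first be made as one enantiomer with three stereocentres, and the corrections after the key step are more numerous. The total would be no shorter than the chosen plan and probably longer.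

Alternative 3: The cut is C6–C7 inside the five-membered ring and opens it to the cross-conjugated dienone A7. In the forward step a chiral Lewis acid would trigger conrotatory closure to the oxyallyl cation, and a trialkylsilane would deliver hydride to C5 and leave the C1=C8 silyl enol ether A6.
- In its favour: A7 should be available in a few steps. The trans relation of aryl and methyl follows from the alkene geometries by the conrotatory rule, a pericyclic control that is more certain than the cation capture that sets C6 in step 7; on this point it is better. The methoxy group polarizes the dienone, and the enol silane is formed regiospecifically at C1.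
- Against it here, structure: the step makes only the cyclopentane. Neither quaternary bridgehead nor the six-membered ring is formed, so the central problem remains and needs a second key step, such as the bis-acylation of alternative 2 with its facial problem.
- Mechanism: absolute control would require a catalyst to dictate the sense of conrotation of an acyclic dienone while silane trapping competes with proton loss. That combination is not established. Acid-induced isomerization of the enol ether alkene would erode the diastereoselectivity. Enantiocontrol rests on a new catalytic step instead of a reduction of established type.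
- Step economy: the sequence to 14 would be the longest of the four.

Key step: step 7

Assumption: the transfer hydrogenation of 5 is taken to follow Felkin–Anh control, so that the (S,S)-catalyst, which gives S carbinols from aryl ketones, consumes the (S)-ketone and gives the like (1S,2S) alcohol; only the C7 configuration is carried to 14.

Step 1
Reactants: 1 1-(4-hydroxy-3-methoxyphenyl)propan-1-one
Product: 2 1-[3-methoxy-4-(triisopropylsilyloxy)phenyl]propan-1-one
Conditions: TIPSCl (1.2 equiv), imidazole (2.5 equiv), DMF, rt
Reagents that add atoms: triisopropylsilyl chloride, CC(C)[Si](Cl)(C(C)C)C(C)C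
Why: Imidazole-mediated silylation of the phenol; the aryl triisopropylsilyl ether should tolerate the weakly basic arylation, the acidic key step and both redox steps, and it is removed by fluoride at the end.

Step 2
Reactants: 3 4-bromo-2,6-dimethoxyphenol
Product: 4 2-(benzyloxy)-5-bromo-1,3-dimethoxybenzene
Conditions: BnBr (1.1 equiv), K2CO3 (1.5 equiv), DMF, 60 °C
Reagents that add atoms: benzyl bromide, BrCc1ccccc1
Why: Williamson ether synthesis; the benzyl group masks the syringyl phenol during the arylation and is removable by hydrogenolysis before any alkene is present, orthogonally to the aryl silyl ether.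

Step 3
Reactants: 2 1-[3-methoxy-4-(triisopropylsilyloxy)phenyl]propan-1-one; 4 2-(benzyloxy)-5-bromo-1,3-dimethoxybenzene
Product: 5 rac-2-[4-(benzyloxy)-3,5-dimethoxyphenyl]-1-[3-methoxy-4-(triisopropylsilyloxy)phenyl]propan-1-one
Conditions: Pd(OAc)2 (2 mol %), 2-dicyclohexylphosphino-2'-methylbiphenyl (4 mol %), K3PO4 (2 equiv), toluene, 80 °C
Reagents that add atoms: none
Why: Palladium-catalysed α-arylation of a ketone enolate; the propiophenone has one enolizable position, the tertiary α-aryl ketone formed resists a second arylation, and K3PO4 is mild enough for the aryl silyl ether. C7 is formed racemic and stays epimerizable, which step 4 exploits.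

Step 4
Reactants: 5 rac-2-[4-(benzyloxy)-3,5-dimethoxyphenyl]-1-[3-methoxy-4-(triisopropylsilyloxy)phenyl]propan-1-one
Product: 6 (1S,2S)-2-[4-(benzyloxy)-3,5-dimethoxyphenyl]-1-[3-methoxy-4-(triisopropylsilyloxy)phenyl]propan-1-ol
Conditions: RuCl(p-cymene)[(S,S)-TsDPEN] (2 mol %), HCO2H/Et3N (1:1), DMF, 40 °C
Reagents that add atoms: none
Why: Asymmetric transfer hydrogenation with dynamic kinetic resolution: the doubly activated C7–H epimerizes in the amine-rich medium while the catalyst delivers hydride to one carbonyl face (S at C6) and, under Felkin–Anh control, reduces the (S)-ketone faster, so C7 is set as S. C6 is a placeholder that is reset in step 7.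

Step 5
Reactants: 6 (1S,2S)-2-[4-(benzyloxy)-3,5-dimethoxyphenyl]-1-[3-methoxy-4-(triisopropylsilyloxy)phenyl]propan-1-ol
Product: 7 4-[(1S,2S)-1-hydroxy-1-[3-methoxy-4-(triisopropylsilyloxy)phenyl]propan-2-yl]-2,6-dimethoxyphenol
Conditions: H2 (1 atm), Pd/C (10 %), EtOAc, rt
Reagents that add atoms: none
Why: Hydrogenolysis of the aryl benzyl ether in a neutral solvent, done before the allyl group exists; the aryl silyl ether is inert and the secondary benzylic alcohol should survive in the absence of acid.

Step 6
Reactants: 7 4-[(1S,2S)-1-hydroxy-1-[3-methoxy-4-(triisopropylsilyloxy)phenyl]propan-2-yl]-2,6-dimethoxyphenol; 8 allyltrimethylsilane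
Product: 9 4-allyl-4-[(1S,2S)-1-hydroxy-1-[3-methoxy-4-(triisopropylsilyloxy)phenyl]propan-2-yl]-2,6-dimethoxycyclohexa-2,5-dien-1-one
Conditions: PhI(OAc)2 (1.1 equiv), 8 (5 equiv), (CF3)2CHOH/CH2Cl2, −20 °C
Reagents that add atoms: none
Why: Oxidative dearomatization of a para-alkyl phenol with an oxidative Hosomi–Sakurai-type allylation: the phenoxenium-type species formed in the fluorinated alcohol is attacked by the allylsilane at the para carbon, which creates the C1 quaternary carbon of the cross-conjugated dienone. C1 is not yet stereogenic because the two enone arms are identical.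

Step 7
Reactants: 9 4-allyl-4-[(1S,2S)-1-hydroxy-1-[3-methoxy-4-(triisopropylsilyloxy)phenyl]propan-2-yl]-2,6-dimethoxycyclohexa-2,5-dien-1-one
Product: 11 (1R,5S,6S,7R,8R)-1-allyl-8-hydroxy-3,5-dimethoxy-6-[3-methoxy-4-(triisopropylsilyloxy)phenyl]-7-methylbicyclo[3.2.1]oct-2-en-4-one, via tetrahydrobenzofuranone 10 (not isolated)
Conditions: TsOH·H2O (0.1 equiv), (CF3)2CHOH/CH2Cl2 (1:4), 0 °C to rt
Reagents that add atoms: none
Why: Protonation of the dienone lets the C6 hydroxyl add reversibly to C8 in a 5-exo-trig oxa-Michael closure, giving the cis-fused 2-aryl tetrahydrobenzofuranone 10 and with it the C4/C5 enol that the open dienone lacks. The para-silyloxybenzylic C6–O bond of 10 then ionizes, leaving the oxygen on C8 as a hydroxyl, and the enol carbon C5 captures the benzylic cation in a 5-(enolexo)-exo-trig closure that forms C5–C6 and the cyclopentane of the bicycle. The closest known reaction types are the acid-induced rearrangement of 2-aryl hydrobenzofuranoid neolignans to bicyclo[3.2.1]octanoids and the desymmetrizing oxa-Michael addition of tethered alcohols to cyclohexadienones. C1 is set by the choice of enone arm: C7, the only stereocentre that persists, directs addition to the arm that keeps its methyl on the convex face, cis to allyl, which becomes exo in the bicycle. C6 is set in the C–C bond formation: with C7–H eclipsing the planar cation (allylic 1,3-strain), C5 attacks the face that places the aryl group trans to methyl, endo. C8 follows from the intramolecular oxygen delivery (hydroxyl syn to the C6–C7 bridge) and C5 from the constraint of the bridged ring. Every step before C–C bond formation is reversible, so both arms and either C6 epimer can funnel through the lowest closing transition state, and quenching of the cation makes that step irreversible. The step needs closure to win over dienone–phenol rearrangement and over proton loss from C7; a catalytic sulfonic acid in a cation-stabilizing, non-nucleophilic solvent at low temperature, together with the five-membered geometry of the closure, is meant to secure this.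

Step 8
Reactants: 11 (1R,5S,6S,7R,8R)-1-allyl-8-hydroxy-3,5-dimethoxy-6-[3-methoxy-4-(triisopropylsilyloxy)phenyl]-7-methylbicyclo[3.2.1]oct-2-en-4-one
Product: 12 (1R,5S,6S,7R)-1-allyl-3,5-dimethoxy-6-[3-methoxy-4-(triisopropylsilyloxy)phenyl]-7-methylbicyclo[3.2.1]oct-2-ene-4,8-dione
Conditions: Dess–Martin periodinane (1.5 equiv), CH2Cl2, rt
Reagents that add atoms: none
Why: Dess–Martin oxidation of the hindered secondary C8 alcohol under non-basic conditions, which avoids retro-aldol cleavage of the β-hydroxy ketone; the phenol is masked, so the oxidant cannot attack the guaiacol ring.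

Step 9
Reactants: 12 (1R,5S,6S,7R)-1-allyl-3,5-dimethoxy-6-[3-methoxy-4-(triisopropylsilyloxy)phenyl]-7-methylbicyclo[3.2.1]oct-2-ene-4,8-dione
Product: 13 (1R,4S,5R,6S,7R)-1-allyl-4-hydroxy-3,5-dimethoxy-6-[3-methoxy-4-(triisopropylsilyloxy)phenyl]-7-methylbicyclo[3.2.1]oct-2-en-8-one
Conditions: CeCl3·7H2O (1.2 equiv), NaBH4 (1.0 equiv), MeOH, −78 °C, then AcOH quench
Reagents that add atoms: none
Why: Luche reduction: CeCl3 steers borohydride to 1,2-reduction of the conjugated C4 ketone in preference to the C8 ketone, which lies between two quaternary carbons. Hydride should approach C4 from the face of the C8 bridge because the endo aryl group on C6 covers the opposite face, which places the new hydroxyl cis to the aryl group (4S).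

Step 10
Reactants: 13 (1R,4S,5R,6S,7R)-1-allyl-4-hydroxy-3,5-dimethoxy-6-[3-methoxy-4-(triisopropylsilyloxy)phenyl]-7-methylbicyclo[3.2.1]oct-2-en-8-one
Product: 14 (1R,4S,5R,6S,7R)-1-allyl-4-hydroxy-6-(4-hydroxy-3-methoxyphenyl)-3,5-dimethoxy-7-methylbicyclo[3.2.1]oct-2-en-8-one
Conditions: TBAF (1.1 equiv), AcOH (1.1 equiv), THF, 0 °C
Reagents that add atoms: none
Why: Fluoride cleavage of the aryl silyl ether; buffering with acetic acid keeps the medium non-basic so that the β-hydroxy ketone is not opened by retro-aldol reaction.

Compound list

1 | 1-(4-hydroxy-3-methoxyphenyl)propan-1-one | CCC(=O)c1ccc(O)c(OC)c1 | starting material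
2 | 1-[3-methoxy-4-(triisopropylsilyloxy)phenyl]propan-1-one | CCC(=O)c1ccc(O[Si](C(C)C)(C(C)C)C(C)C)c(OC)c1 | intermediate
3 | 4-bromo-2,6-dimethoxyphenol | COc1cc(Br)cc(OC)c1O | starting material
4 | 2-(benzyloxy)-5-bromo-1,3-dimethoxybenzene | COc1cc(Br)cc(OC)c1OCc1ccccc1 | intermediate
5 | rac-2-[4-(benzyloxy)-3,5-dimethoxyphenyl]-1-[3-methoxy-4-(triisopropylsilyloxy)phenyl]propan-1-one | CC(C(=O)c1ccc(O[Si](C(C)C)(C(C)C)C(C)C)c(OC)c1)c1cc(OC)c(OCc2ccccc2)c(OC)c1 | intermediate
6 | (1S,2S)-2-[4-(benzyloxy)-3,5-dimethoxyphenyl]-1-[3-methoxy-4-(triisopropylsilyloxy)phenyl]propan-1-ol | COc1cc(cc(OC)c1OCc1ccccc1)[C@H](C)[C@H](O)c1ccc(O[Si](C(C)C)(C(C)C)C(C)C)c(OC)c1 | intermediate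
7 | 4-[(1S,2S)-1-hydroxy-1-[3-methoxy-4-(triisopropylsilyloxy)phenyl]propan-2-yl]-2,6-dimethoxyphenol | COc1cc(cc(OC)c1O)[C@H](C)[C@H](O)c1ccc(O[Si](C(C)C)(C(C)C)C(C)C)c(OC)c1 | intermediate
8 | allyltrimethylsilane | C=CC[Si](C)(C)C | starting material
9 | 4-allyl-4-[(1S,2S)-1-hydroxy-1-[3-methoxy-4-(triisopropylsilyloxy)phenyl]propan-2-yl]-2,6-dimethoxycyclohexa-2,5-dien-1-one | C=CCC1(C=C(OC)C(=O)C(OC)=C1)[C@H](C)[C@H](O)c1ccc(O[Si](C(C)C)(C(C)C)C(C)C)c(OC)c1 | intermediate
10 | (2S,3S,3aR,7aR)-3a-allyl-5,7-dimethoxy-2-[3-methoxy-4-(triisopropylsilyloxy)phenyl]-3-methyl-3,3a,7,7a-tetrahydro-1-benzofuran-6(2H)-one (cis-fused, aryl and methyl trans, methyl cis to allyl; both epimers at the methoxy-bearing C5) | C=CC[C@@]12C=C(OC)C(=O)C(OC)[C@@H]1O[C@H](c1ccc(O[Si](C(C)C)(C(C)C)C(C)C)c(OC)c1)[C@H]2C | intermediate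
11 | (1R,5S,6S,7R,8R)-1-allyl-8-hydroxy-3,5-dimethoxy-6-[3-methoxy-4-(triisopropylsilyloxy)phenyl]-7-methylbicyclo[3.2.1]oct-2-en-4-one | C=CC[C@@]12C=C(OC)C(=O)[C@@](OC)([C@@H]1O)[C@H](c1ccc(O[Si](C(C)C)(C(C)C)C(C)C)c(OC)c1)[C@H]2C | intermediate
12 | (1R,5S,6S,7R)-1-allyl-3,5-dimethoxy-6-[3-methoxy-4-(triisopropylsilyloxy)phenyl]-7-methylbicyclo[3.2.1]oct-2-ene-4,8-dione | C=CC[C@@]12C=C(OC)C(=O)[C@@](OC)(C1=O)[C@H](c1ccc(O[Si](C(C)C)(C(C)C)C(C)C)c(OC)c1)[C@H]2C | intermediate
13 | (1R,4S,5R,6S,7R)-1-allyl-4-hydroxy-3,5-dimethoxy-6-[3-methoxy-4-(triisopropylsilyloxy)phenyl]-7-methylbicyclo[3.2.1]oct-2-en-8-one | C=CC[C@@]12C=C(OC)[C@H](O)[C@@](OC)(C1=O)[C@H](c1ccc(O[Si](C(C)C)(C(C)C)C(C)C)c(OC)c1)[C@H]2C | intermediate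
14 | (1R,4S,5R,6S,7R)-1-allyl-4-hydroxy-6-(4-hydroxy-3-methoxyphenyl)-3,5-dimethoxy-7-methylbicyclo[3.2.1]oct-2-en-8-one | C=CC[C@@]12C=C(OC)[C@H](O)[C@@](OC)(C1=O)[C@H](c1ccc(O)c(OC)c1)[C@H]2C | target

Total step count: 10. Longest linear sequence: 9 steps (steps 1 and 3 to 10, from 1).

Least certain steps

Step 7 (key step). The most likely failures are processes that compete with the enol capture:
- loss of the C7 proton from the benzylic cation, which gives a styrene and, through reprotonation, erodes the C7 configuration and with it the enantiomeric purity;
- dienone–phenol rearrangement of the protonated dienone;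
- cation–olefin cyclization onto the allyl group;
- insufficient arm selectivity, which would give the methyl-endo diastereomer;
- retro-aldol opening of the product on prolonged exposure to acid.

The fallback separates the events and replaces the protic enol by a preformed enol silane. It sets out from 9, which is cyclized with catalytic DBU in THF to the tetrahydrobenzofuranone 10, now isolated. Soft enolization with TMSOTf and Et3N in CH2Cl2 at −78 °C would give the 6-O-trimethylsilyl dienol ether of 10, F1. Catalytic TMSOTf at −78 °C would then ionize the benzylic C–O bond and let the enol silane alkylate the cation (intramolecular Mukaiyama-type alkylation) to give the 8-O-trimethylsilyl ether of 11, F2. Mild aqueous acetic acid in THF would remove the silyl group and return to the route at 11.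

Step 6. The allylsilane may attack a methoxy-bearing ortho carbon instead of the hindered para carbon, the oxidized phenol may lose the C7 proton to give a quinone methide, or the benzylic alcohol may ionize in the fluorinated solvent and be allylated at C6. The fallback delivers the allyl group intramolecularly. It sets out from 7, which is O-allylated at the phenol with allyl bromide and K2CO3 in acetone to give the allyl ether of 7, (1S,2S)-2-[4-(allyloxy)-3,5-dimethoxyphenyl]-1-[3-methoxy-4-(triisopropylsilyloxy)phenyl]propan-1-ol F3. Heating in N,N-diethylaniline at 170–190 °C would cause a Claisen shift to the ortho dienone 6-allyl-2,6-dimethoxy-4-[(1S,2S)-1-hydroxy-1-[3-methoxy-4-(triisopropylsilyloxy)phenyl]propan-2-yl]cyclohexa-2,4-dien-1-one F4. A Cope shift would then pass the allyl group on to the para carbon and return to the route at 9.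

Step 9. The strained C8 ketone may be reduced in competition, hydride may arrive from the wrong face of C4, or methoxide may open the non-enolizable 1,3-diketone by retro-Claisen cleavage. The fallback changes the order of the redox steps. It sets out from 11, which has no competing ketone, and Luche reduction would give the 4,8-diol F5. Selective silylation of the less hindered allylic C4 hydroxyl with TESCl and imidazole would give the 4-O-triethylsilyl ether of the diol, F6. Dess–Martin oxidation of the C8 alcohol would give the 4-O-triethylsilyl ether of 13, F7. TBAF buffered with AcOH would remove both silyl groups and return to the route at 14.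

Step 4. Epimerization at C7 may be slower than reduction, so the dynamic resolution would be incomplete; the α-branched ketone may react sluggishly; or the matching of catalyst and substrate may be opposite to the Felkin–Anh assumption. In the last case the antipodal catalyst would be used, since C6 is irrelevant. The fallback sets C7 in the C–C bond formation instead:
- From 2, bromination with CuBr2 in EtOAc at reflux would give rac-2-bromo-1-[3-methoxy-4-(triisopropylsilyloxy)phenyl]propan-1-one F8.
- From 4, magnesium in THF would give [4-(benzyloxy)-3,5-dimethoxyphenyl]magnesium bromide F9, and ZnI2 would convert it into [4-(benzyloxy)-3,5-dimethoxyphenyl]zinc iodide F10.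
- A stereoconvergent Negishi coupling of F8 with F10 (NiCl2·glyme, chiral pybox ligand, glyme/THF, −30 °C) would give the (S)-ketone (S)-2-[4-(benzyloxy)-3,5-dimethoxyphenyl]-1-[3-methoxy-4-(triisopropylsilyloxy)phenyl]propan-1-one F11 under non-basic conditions.
- Immediate Felkin–Anh-selective reduction with LiBH(s-Bu)3 in THF at −78 °C would return to the route at 6.

Further compounds

F1 | step 7 | 6-O-trimethylsilyl dienol ether of 10 | C=CC[C@@]12C=C(OC)C(O[Si](C)(C)C)=C(OC)[C@@H]1O[C@H](c1ccc(O[Si](C(C)C)(C(C)C)C(C)C)c(OC)c1)[C@H]2C
F2 | step 7 | 8-O-trimethylsilyl ether of 11 | C=CC[C@@]12C=C(OC)C(=O)[C@@](OC)([C@@H]1O[Si](C)(C)C)[C@H](c1ccc(O[Si](C(C)C)(C(C)C)C(C)C)c(OC)c1)[C@H]2C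
F3 | step 6 | (1S,2S)-2-[4-(allyloxy)-3,5-dimethoxyphenyl]-1-[3-methoxy-4-(triisopropylsilyloxy)phenyl]propan-1-ol | C=CCOc1c(OC)cc(cc1OC)[C@H](C)[C@H](O)c1ccc(O[Si](C(C)C)(C(C)C)C(C)C)c(OC)c1
F4 | step 6 | 6-allyl-2,6-dimethoxy-4-[(1S,2S)-1-hydroxy-1-[3-methoxy-4-(triisopropylsilyloxy)phenyl]propan-2-yl]cyclohexa-2,4-dien-1-one (both epimers at the allyl-bearing carbon) | C=CCC1(OC)C=C([C@H](C)[C@H](O)c2ccc(O[Si](C(C)C)(C(C)C)C(C)C)c(OC)c2)C=C(OC)C1=O
F5 | step 9 | 1-allyl-3,5-dimethoxy-6-[3-methoxy-4-(triisopropylsilyloxy)phenyl]-7-methylbicyclo[3.2.1]oct-2-ene-4,8-diol (C4 as in 14, C8 as in 11) | C=CC[C@@]12C=C(OC)[C@H](O)[C@@](OC)([C@@H]1O)[C@H](c1ccc(O[Si](C(C)C)(C(C)C)C(C)C)c(OC)c1)[C@H]2C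
F6 | step 9 | 4-O-triethylsilyl ether of F5 | C=CC[C@@]12C=C(OC)[C@H](O[Si](CC)(CC)CC)[C@@](OC)([C@@H]1O)[C@H](c1ccc(O[Si](C(C)C)(C(C)C)C(C)C)c(OC)c1)[C@H]2C
F7 | step 9 | 4-O-triethylsilyl ether of 13 | C=CC[C@@]12C=C(OC)[C@H](O[Si](CC)(CC)CC)[C@@](OC)(C1=O)[C@H](c1ccc(O[Si](C(C)C)(C(C)C)C(C)C)c(OC)c1)[C@H]2C
F8 | step 4 | rac-2-bromo-1-[3-methoxy-4-(triisopropylsilyloxy)phenyl]propan-1-one | CC(Br)C(=O)c1ccc(O[Si](C(C)C)(C(C)C)C(C)C)c(OC)c1
F9 | step 4 | [4-(benzyloxy)-3,5-dimethoxyphenyl]magnesium bromide | COc1cc([Mg]Br)cc(OC)c1OCc1ccccc1
F10 | step 4 | [4-(benzyloxy)-3,5-dimethoxyphenyl]zinc iodide | COc1cc([Zn]I)cc(OC)c1OCc1ccccc1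
F11 | step 4 | (S)-2-[4-(benzyloxy)-3,5-dimethoxyphenyl]-1-[3-methoxy-4-(triisopropylsilyloxy)phenyl]propan-1-one | COc1cc(cc(OC)c1OCc1ccccc1)[C@H](C)C(=O)c1ccc(O[Si](C(C)C)(C(C)C)C(C)C)c(OC)c1
A1 | alternative 1 | 1-allyl-4-(tert-butyldimethylsilyloxy)-6-[4-(tert-butyldimethylsilyloxy)-3-methoxyphenyl]-3,5-dimethoxy-7-methylbicyclo[3.2.1]octan-8-one | C=CC[C@@]12C[C@@H](OC)[C@H](O[Si](C)(C)C(C)(C)C)[C@@](OC)(C1=O)[C@H](c1ccc(O[Si](C)(C)C(C)(C)C)c(OC)c1)[C@H]2C
A2 | alternative 1 | 2-[1-(tert-butyldimethylsilyloxy)-2,2-dimethoxyethyl]-3-[4-(tert-butyldimethylsilyloxy)-3-methoxyphenyl]-2-methoxy-4-methyl-1-(penta-1,4-dien-2-yl)cyclobutan-1-ol | C=CCC(=C)[C@@]1(O)[C@H](C)[C@@H](c2ccc(O[Si](C)(C)C(C)(C)C)c(OC)c2)[C@@]1(OC)[C@@H](O[Si](C)(C)C(C)(C)C)C(OC)OC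
A3 | alternative 2 | 1-allyl-6-[4-(tert-butyldimethylsilyloxy)-3-methoxyphenyl]-2-hydroxy-3,5-dimethoxy-7-methylbicyclo[3.2.1]oct-2-ene-4,8-dione | C=CC[C@@]12C(O)=C(OC)C(=O)[C@@](OC)(C1=O)[C@H](c1ccc(O[Si](C)(C)C(C)(C)C)c(OC)c1)[C@H]2C
A4 | alternative 2 | [2-allyl-4-[4-(tert-butyldimethylsilyloxy)-3-methoxyphenyl]-5-methoxy-3-methylcyclopent-1-en-1-yl]oxytrimethylsilane | C=CCC1=C(O[Si](C)(C)C)[C@H](OC)[C@H](c2ccc(O[Si](C)(C)C(C)(C)C)c(OC)c2)[C@H]1C
A5 | alternative 2 | 2-methoxypropanedioyl dichloride (methoxymalonyl dichloride) | COC(C(Cl)=O)C(Cl)=O
A6 | alternative 3 | [2-allyl-4-[4-(tert-butyldimethylsilyloxy)-3-methoxyphenyl]-5-methoxy-3-methylcyclopent-1-en-1-yl]oxytriethylsilane | C=CCC1=C(O[Si](CC)(CC)CC)[C@H](OC)[C@H](c2ccc(O[Si](C)(C)C(C)(C)C)c(OC)c2)[C@H]1C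
A7 | alternative 3 | (1Z,4E)-4-allyl-1-[4-(tert-butyldimethylsilyloxy)-3-methoxyphenyl]-2-methoxyhexa-1,4-dien-3-one | C/C=C(/C(=O)/C(OC)=C/c1ccc(O[Si](C)(C)C(C)(C)C)c(OC)c1)CC=C
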